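**Plan**
Locants: target = bicyclo[3.2.1]oct-2-en-8-one with C1 (allyl bridgehead), C2=C3(OMe), C4 (carbinol), C5 (OMe bridgehead), C6 (aryl), C7 (methyl), C8 (ketone); ring A = C1–C2–C3–C4–C5–C8, ring B = cyclopentanone C1–C8–C5–C6–C7.
Enabling feature: in ring A the bridgehead C5 is the α-carbon of the C8 ketone and carries the oxygenated C4, and C2=C3(OMe)–C4 is an α-methoxy enone once C4 is a ketone. This is a Dieckmann retron plus the trace of a β-methoxide elimination.
Cuts (retrosynthetic order): C4–H (hydride to the 4,8-dione); C4–C5 of ring A (ketone enolate onto a side-chain ester); C1–C2 (Mukaiyama addition of a C2–C3–C4 acetal ester); then C7–CH3, C1–allyl, C5–O and C6–aryl on cyclopent-2-enone.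
Forward order: aryl bromide → ring B built on cyclopent-2-enone by two conjugate additions (aryl at C6, methyl at C7) with C5 oxygenation and C1 allylation in between → C1–C2 bond → ring A closed last → C4 reduction → desilylation.
Stereochemistry: C6 from the [Rh(OH)((R)-binap)]2-catalysed aryl addition; C7 trans to the aryl group (cuprate); C1 chain anti to the C7 methyl; C5 dictated by the C1 tether (only a cis-1,3 bridge can form); C4 by exo hydride attack.

Key step: step 11

Remarks:
- Ar = 3-methoxy-4-(triisopropylsilyloxy)phenyl. In the Why lines C1–C8 always mean the target locants defined above.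
- Assumption: [Rh(OH)((R)-binap)]2 is taken to add this aryl group with the same facial sense as simple aryl groups, giving the (R)-silyl enol ether 7; if the sense were opposite, the (S)-ligand would be used.
- C5 is drawn trans to the aryl group in 8–19; its configuration is erased in step 11.

**Step 1**
Reactants: 1 4-bromo-2-methoxyphenol
Product: 2 (4-bromo-2-methoxyphenoxy)triisopropylsilane
Conditions: TIPSCl, imidazole, DMF, 25 °C
Reagents that add atoms: chlorotriisopropylsilane, CC(C)[Si](Cl)(C(C)C)C(C)C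
Why: Imidazole-promoted silylation gives a bulky aryl silyl ether that should survive the organometallic, oxidative and Lewis-acidic steps and is cleaved by fluoride at the end; no stereocentre is formed.

**Step 2**
Reactants: 2 (4-bromo-2-methoxyphenoxy)triisopropylsilane; 3 cyclopent-2-en-1-one
Product: 7 (R)-3-Ar-1-(trimethylsilyloxy)cyclopent-1-ene, via aryllithium 4 (not isolated), via aryltitanium triisopropoxide 5 (not isolated), via titanium enolate 6 (not isolated)
Conditions: n-BuLi, THF, −78 °C; ClTi(OiPr)3, −78 → 20 °C; 3, [Rh(OH)((R)-binap)]2 (1.5 mol %), THF, 20 °C; then LiOiPr, TMSCl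
Reagents that add atoms: chlorotrimethylsilane, C[Si](C)(C)Cl
Why: Asymmetric 1,4-addition of an aryltitanium reagent (Hayashi–Miyaura-type conjugate addition) sets C6 under control of the (R)-BINAP ligand in the aryl–rhodium carbometalation of the enone, and silylation of the titanium enolate keeps the enol double bond regiodefined toward C5.

**Step 3**
Reactants: 7 (R)-3-Ar-1-(trimethylsilyloxy)cyclopent-1-ene
Product: 9 (2S,3S)-3-Ar-2-hydroxycyclopentan-1-one, via silyloxy ketone 8 (not isolated)
Conditions: mCPBA, CH2Cl2, −20 → 0 °C; then 1 M HCl, THF, 0 °C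
Reagents that add atoms: 3-chloroperoxybenzoic acid, OOC(=O)c1cccc(Cl)c1
Why: Rubottom oxidation: the peracid epoxidises the enol silane on the face anti to the neighbouring aryl group and silyl migration gives the trans 2-silyloxy ketone, which is hydrolysed to the α-hydroxy ketone (this centre becomes planar again in step 11, so its configuration is not critical).

**Step 4**
Reactants: 9 (2S,3S)-3-Ar-2-hydroxycyclopentan-1-one
Product: 10 (2S,3S)-3-Ar-2-methoxycyclopentan-1-one
Conditions: MeI, Ag2O, 4 Å molecular sieves, CH2Cl2, 25 °C, dark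
Reagents that add atoms: iodomethane, CI
Why: Purdie-type O-methylation with MeI/Ag2O converts the α-ketol into its methyl ether under non-basic conditions, so no enolate chemistry interferes and no new stereocentre is formed.

**Step 5**
Reactants: 10 (2S,3S)-3-Ar-2-methoxycyclopentan-1-one
Product: 12 (4S,5S)-4-Ar-5-methoxycyclopent-2-en-1-one, via kinetic enol silane 11 (not isolated)
Conditions: LiN(i-Pr)2, THF, −78 °C; TMSCl; then Pd(OAc)2 (1.05 equiv), MeCN, 25 °C
Reagents that add atoms: none
Why: Kinetic deprotonation should occur at the unhindered C1 methylene and not at the methoxy-bearing tertiary C5, and Saegusa–Ito oxidation of the enol silane gives the C1=C7 enone under neutral conditions that leave the benzylic C6 stereocentre untouched.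

**Step 6**
Reactants: 12 (4S,5S)-4-Ar-5-methoxycyclopent-2-en-1-one
Product: 13 (4S,5S)-4-Ar-2-iodo-5-methoxycyclopent-2-en-1-one
Conditions: I2, pyridine, CH2Cl2, 0 → 25 °C
Reagents that add atoms: iodine, II
Why: α-Iodination of the enone by pyridine-mediated conjugate addition, iodination and elimination places iodine on C1 only; no new stereocentre.

**Step 7**
Reactants: 13 (4S,5S)-4-Ar-2-iodo-5-methoxycyclopent-2-en-1-one
Product: 14 (4S,5S)-2-allyl-4-Ar-5-methoxycyclopent-2-en-1-one
Conditions: allylSnBu3, Pd2(dba)3 (2.5 mol %), AsPh3, CuI, DMF, 25 °C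
Reagents that add atoms: allyltributylstannane, C=CC[Sn](CCCC)(CCCC)CCCC
Why: Stille coupling of the α-iodoenone installs the C1 allyl group under neutral conditions that should not epimerise C6.

**Step 8**
Reactants: 15 methyl methoxyacetate
Product: 17 methyl 2,3,3-trimethoxypropanoate (racemic), via sodium formyl ester enolate 16 (not isolated)
Conditions: HCO2Me, NaOMe, Et2O, 0 → 25 °C; then dry HCl, MeOH, 0 → 25 °C
Reagents that add atoms: methyl formate, COC=O; methanol, CO
Why: Crossed Claisen formylation followed by acid-catalysed acetalisation gives the three-carbon unit (future C2, C3, C4) with the C3 methoxy group in place and C2 as a latent oxocarbenium ion; its stereocentre is racemic and is destroyed in step 11.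

**Step 9**
Reactants: 14 (4S,5S)-2-allyl-4-Ar-5-methoxycyclopent-2-en-1-one
Product: 18 (3R,4S,5S)-2-allyl-4-Ar-5-methoxy-3-methyl-1-(trimethylsilyloxy)cyclopent-1-ene
Conditions: Me2CuLi (from CuI and MeLi), TMSCl, THF, −78 °C; Et3N, pentane work-up
Reagents that add atoms: lithium dimethylcuprate, [Li+].C[Cu-]C; chlorotrimethylsilane, C[Si](C)(C)Cl
Why: Conjugate addition of Me2CuLi with in situ silylation delivers methyl to C7 anti to the adjacent C6 aryl group (trans) and gives the tetrasubstituted C1 enol silane regiospecifically.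

**Step 10**
Reactants: 18 (3R,4S,5S)-2-allyl-4-Ar-5-methoxy-3-methyl-1-(trimethylsilyloxy)cyclopent-1-ene; 17 methyl 2,3,3-trimethoxypropanoate
Product: 19 methyl 3-[(1R,2R,3S,4S)-1-allyl-3-Ar-4-methoxy-2-methyl-5-oxocyclopentyl]-2,3-dimethoxypropanoate
Conditions: TMSOTf (0.3 equiv), CH2Cl2, −78 → −30 °C
Reagents that add atoms: none
Why: Mukaiyama addition of the enol silane to the oxocarbenium ion from acetal 17 creates the quaternary C1; the electrophile should approach anti to the vicinal C7 methyl (held pseudoaxial by allylic 1,2-strain with the C1 allyl group), so the chain ends cis to the aryl group and trans to methyl, and the two side-chain stereocentres are a mixture that vanishes in step 11.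

**Step 11**
Reactants: 19 methyl 3-[(1R,2R,3S,4S)-1-allyl-3-Ar-4-methoxy-2-methyl-5-oxocyclopentyl]-2,3-dimethoxypropanoate
Product: 21 (1S,5R,6R,7S)-5-allyl-7-Ar-1,3-dimethoxy-6-methylbicyclo[3.2.1]oct-3-ene-2,8-dione, via bridged methoxy diketone 20 (not isolated)
Conditions: LiN(SiMe3)2 (2.2 equiv), THF, −78 → 0 °C; then AcOH
Reagents that add atoms: none
Why: LiN(SiMe3)2 removes the only acidic ketone α-hydrogen (C5–H; C1 is quaternary and the ester α-hydrogen is less acidic), the α-methoxy enolate attacks the side-chain ester carbonyl C4 and expels methoxide to give bridged diketone 20, and E1cB loss of the C2 methoxy group (C3–H is now α to the C4 ketone) installs the C2=C3 enol ether and makes the sequence irreversible. The closest known reaction types are the Dieckmann-type intramolecular Claisen acylation of a ketone enolate that gives bridged bicyclic β-diketones and the β-alkoxy elimination that gives α-alkoxy enones. Ring A closes in the 6-(enolexo)-exo-trig mode, C5 bonding to C4 with the leaving methoxide exocyclic. The new stereocentre C5 is controlled by the tether: the chain is fixed on C1 and can reach C5 only on its own face, so the one-carbon C8 bridge enforces the cis-1,3 junction and the earlier C5 configuration, erased in the enolate, is irrelevant. The step needs C- over O-acylation and survival of the non-enolisable β-diketone; O-acylation would give an enol lactone that is itself an acyl donor and should revert, and LiOMe in THF at low temperature should be a poor nucleophile toward the product.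

**Step 12**
Reactants: 21 (1S,5R,6R,7S)-5-allyl-7-Ar-1,3-dimethoxy-6-methylbicyclo[3.2.1]oct-3-ene-2,8-dione
Product: 22 (1R,4S,5R,6S,7R)-1-allyl-6-Ar-4-hydroxy-3,5-dimethoxy-7-methylbicyclo[3.2.1]oct-2-en-8-one
Conditions: NaBH4, CeCl3·7H2O, MeOH, −78 °C
Reagents that add atoms: none
Why: Luche reduction: the C4 enone carbonyl, flanked by the chelating C3 and C5 methoxy groups and activated by CeCl3, should take hydride 1,2 on its exo face (the endo face is covered by the C6 aryl group) to give the endo 4S alcohol, while the C8 ketone between two fully substituted bridgeheads is expected to react more slowly.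

**Step 13**
Reactants: 22 (1R,4S,5R,6S,7R)-1-allyl-6-Ar-4-hydroxy-3,5-dimethoxy-7-methylbicyclo[3.2.1]oct-2-en-8-one
Product: 23 (1R,4S,5R,6S,7R)-4-hydroxy-6-(4-hydroxy-3-methoxyphenyl)-3,5-dimethoxy-7-methyl-1-(prop-2-en-1-yl)bicyclo[3.2.1]oct-2-en-8-one
Conditions: TBAF, AcOH, THF, 0 °C
Reagents that add atoms: none
Why: Fluoride cleaves the aryl silyl ether, and the acetic acid buffer should protect the β-hydroxy ketone from retro-aldol opening and the enol ether from hydrolysis.

**Compound list**
1 | 4-bromo-2-methoxyphenol | COc1cc(Br)ccc1O | starting material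
2 | (4-bromo-2-methoxyphenoxy)triisopropylsilane | COc1cc(Br)ccc1O[Si](C(C)C)(C(C)C)C(C)C | intermediate
3 | cyclopent-2-en-1-one | O=C1C=CCC1 | starting material
4 | aryllithium ArLi | [Li]c1ccc(O[Si](C(C)C)(C(C)C)C(C)C)c(OC)c1 | intermediate
5 | aryltitanium triisopropoxide ArTi(OiPr)3 | CC(C)O[Ti](OC(C)C)(OC(C)C)c1ccc(O[Si](C(C)C)(C(C)C)C(C)C)c(OC)c1 | intermediate
6 | triisopropoxytitanium (R)-3-Ar-cyclopent-1-en-1-olate | CC(C)O[Ti](OC(C)C)(OC(C)C)OC1=C[C@H](c2ccc(O[Si](C(C)C)(C(C)C)C(C)C)c(OC)c2)CC1 | intermediate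
7 | (R)-3-Ar-1-(trimethylsilyloxy)cyclopent-1-ene | C[Si](C)(C)OC1=C[C@H](c2ccc(O[Si](C(C)C)(C(C)C)C(C)C)c(OC)c2)CC1 | intermediate
8 | (2S,3S)-3-Ar-2-(trimethylsilyloxy)cyclopentan-1-one (trans) | O=C1[C@@H](O[Si](C)(C)C)[C@H](c2ccc(O[Si](C(C)C)(C(C)C)C(C)C)c(OC)c2)CC1 | intermediate
9 | (2S,3S)-3-Ar-2-hydroxycyclopentan-1-one (trans) | O=C1[C@@H](O)[C@H](c2ccc(O[Si](C(C)C)(C(C)C)C(C)C)c(OC)c2)CC1 | intermediate
10 | (2S,3S)-3-Ar-2-methoxycyclopentan-1-one (trans) | O=C1[C@@H](OC)[C@H](c2ccc(O[Si](C(C)C)(C(C)C)C(C)C)c(OC)c2)CC1 | intermediate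
11 | (4S,5S)-4-Ar-5-methoxy-1-(trimethylsilyloxy)cyclopent-1-ene | C[Si](C)(C)OC1=CC[C@@H](c2ccc(O[Si](C(C)C)(C(C)C)C(C)C)c(OC)c2)[C@@H]1OC | intermediate
12 | (4S,5S)-4-Ar-5-methoxycyclopent-2-en-1-one | O=C1C=C[C@@H](c2ccc(O[Si](C(C)C)(C(C)C)C(C)C)c(OC)c2)[C@@H]1OC | intermediate
13 | (4S,5S)-4-Ar-2-iodo-5-methoxycyclopent-2-en-1-one | O=C1C(I)=C[C@@H](c2ccc(O[Si](C(C)C)(C(C)C)C(C)C)c(OC)c2)[C@@H]1OC | intermediate
14 | (4S,5S)-2-allyl-4-Ar-5-methoxycyclopent-2-en-1-one | O=C1C(CC=C)=C[C@@H](c2ccc(O[Si](C(C)C)(C(C)C)C(C)C)c(OC)c2)[C@@H]1OC | intermediate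
15 | methyl methoxyacetate | COCC(=O)OC | starting material
16 | sodium enolate of methyl 2-methoxy-3-oxopropanoate | [Na+].[O-]C=C(OC)C(=O)OC | intermediate
17 | methyl 2,3,3-trimethoxypropanoate (racemic) | COC(OC)C(OC)C(=O)OC | intermediate
18 | (3R,4S,5S)-2-allyl-4-Ar-5-methoxy-3-methyl-1-(trimethylsilyloxy)cyclopent-1-ene (methyl trans to Ar) | C[Si](C)(C)OC1=C(CC=C)[C@H](C)[C@@H](c2ccc(O[Si](C(C)C)(C(C)C)C(C)C)c(OC)c2)[C@@H]1OC | intermediate
19 | methyl 3-[(1R,2R,3S,4S)-1-allyl-3-Ar-4-methoxy-2-methyl-5-oxocyclopentyl]-2,3-dimethoxypropanoate (side-chain carbons: mixture; chain cis to Ar, trans to methyl) | O=C1[C@@](CC=C)(C(OC)C(OC)C(=O)OC)[C@H](C)[C@@H](c2ccc(O[Si](C(C)C)(C(C)C)C(C)C)c(OC)c2)[C@@H]1OC | intermediate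
20 | 1-allyl-6-Ar-2,3,5-trimethoxy-7-methylbicyclo[3.2.1]octane-4,8-dione (target locants; ring stereocentres as in 21, C2/C3 mixture) | C=CC[C@@]12C(OC)C(OC)C(=O)[C@@](OC)(C1=O)[C@H](c1ccc(O[Si](C(C)C)(C(C)C)C(C)C)c(OC)c1)[C@H]2C | intermediate
21 | (1S,5R,6R,7S)-5-allyl-7-Ar-1,3-dimethoxy-6-methylbicyclo[3.2.1]oct-3-ene-2,8-dione (aryl endo, methyl exo) | C=CC[C@@]12C=C(OC)C(=O)[C@@](OC)(C1=O)[C@H](c1ccc(O[Si](C(C)C)(C(C)C)C(C)C)c(OC)c1)[C@H]2C | intermediate
22 | (1R,4S,5R,6S,7R)-1-allyl-6-Ar-4-hydroxy-3,5-dimethoxy-7-methylbicyclo[3.2.1]oct-2-en-8-one | C=CC[C@@]12C=C(OC)[C@H](O)[C@@](OC)(C1=O)[C@H](c1ccc(O[Si](C(C)C)(C(C)C)C(C)C)c(OC)c1)[C@H]2C | intermediate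
23 | (1R,4S,5R,6S,7R)-4-hydroxy-6-(4-hydroxy-3-methoxyphenyl)-3,5-dimethoxy-7-methyl-1-(prop-2-en-1-yl)bicyclo[3.2.1]oct-2-en-8-one | C=CC[C@@]12C=C(OC)[C@H](O)[C@@](OC)(C1=O)[C@H](c1ccc(O)c(OC)c1)[C@H]2C | target

**Step count**
Total: 13 steps. Longest linear sequence: 12 steps (steps 1–7 and 9–13); step 8 prepares the three-carbon reagent.

**Steps most likely to fail**

Step 11 (ring A closure). The liberated methoxide may open the strained, non-enolisable β-diketone by retro-Claisen cleavage, or the ester chain may eliminate methanol first to a (Z)-acrylate that cannot reach C5. The fallback closes ring A at the aldehyde oxidation level by an aldol addition. It sets out from 19: LiAlH4 in THF should reduce ketone and ester to the diol F1. Swern oxidation should give the keto aldehyde F2. K2CO3 in MeOH should then bring about β-elimination of methanol to the enal, E/Z equilibration by reversible methoxide addition, and aldol attack of the C5 enolate on the aldehyde, giving the bridged hydroxy enol ether F3 (C4 epimers, both usable). Dess–Martin oxidation of F3 comes back to the route at 21.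

Step 12 (C4 reduction). Hydride may add competitively to the strained C8 ketone. The fallback replaces chemoselective reduction by global reduction and steric differentiation. It sets out from 21: excess NaBH4 in MeOH should give the diol F4, with C4 still reduced from the exo face. TESCl and imidazole should silylate only the C4 hydroxyl, because the C8 carbinol lies between two fully substituted bridgeheads, giving the silyl ether F5. Dess–Martin oxidation of the C8 carbinol should give the ketone F6. TBAF with AcOH removes both silyl groups and comes back to the route at 23.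

Step 10 (quaternary C1). The deactivated oxocarbenium ion may react too slowly with the hindered enol silane, so that protodesilylation or poor facial selectivity takes over. The fallback forms the C1–C2 bond by α-alkenylation of the ketone enolate. It sets out from 18 and from the sodium enolate 16: 16 with PhNTf2 should give the enol triflate F7, with the triflyloxy group cis to the ester through the chelated enolate. The lithium enolate made from 18 with MeLi is coupled with F7 using Pd2(dba)3 and P(t-Bu)3 in THF to give the keto acrylate F8, in which C1 is cis to the ester. LiN(SiMe3)2 then closes ring A directly and comes back to the route at 21.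

**Further compounds**
F1 | step 11 | 2-allyl-4-Ar-2-(3-hydroxy-1,2-dimethoxypropyl)-5-methoxy-3-methylcyclopentan-1-ol (ring stereocentres as in 19, carbinol and side-chain carbons as mixtures) | OC1[C@@](CC=C)(C(OC)C(OC)CO)[C@H](C)[C@@H](c2ccc(O[Si](C(C)C)(C(C)C)C(C)C)c(OC)c2)[C@@H]1OC
F2 | step 11 | 3-[1-allyl-3-Ar-4-methoxy-2-methyl-5-oxocyclopentyl]-2,3-dimethoxypropanal (ring stereocentres as in 19) | O=C1[C@@](CC=C)(C(OC)C(OC)C=O)[C@H](C)[C@@H](c2ccc(O[Si](C(C)C)(C(C)C)C(C)C)c(OC)c2)[C@@H]1OC
F3 | step 11 | 1-allyl-6-Ar-4-hydroxy-3,5-dimethoxy-7-methylbicyclo[3.2.1]oct-2-en-8-one, C4 epimers | C=CC[C@@]12C=C(OC)C(O)[C@@](OC)(C1=O)[C@H](c1ccc(O[Si](C(C)C)(C(C)C)C(C)C)c(OC)c1)[C@H]2C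
F4 | step 12 | 1-allyl-6-Ar-3,5-dimethoxy-7-methylbicyclo[3.2.1]oct-2-ene-4,8-diol (C4 as in 22, C8 carbinol configuration open) | C=CC[C@@]12C=C(OC)[C@H](O)[C@@](OC)(C1O)[C@H](c1ccc(O[Si](C(C)C)(C(C)C)C(C)C)c(OC)c1)[C@H]2C
F5 | step 12 | C4 triethylsilyl ether of F4 | C=CC[C@@]12C=C(OC)[C@H](O[Si](CC)(CC)CC)[C@@](OC)(C1O)[C@H](c1ccc(O[Si](C(C)C)(C(C)C)C(C)C)c(OC)c1)[C@H]2C
F6 | step 12 | C4 triethylsilyl ether of 22 | C=CC[C@@]12C=C(OC)[C@H](O[Si](CC)(CC)CC)[C@@](OC)(C1=O)[C@H](c1ccc(O[Si](C(C)C)(C(C)C)C(C)C)c(OC)c1)[C@H]2C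
F7 | step 10 | methyl 2-methoxy-3-(trifluoromethylsulfonyloxy)prop-2-enoate, triflyloxy cis to the ester | COC(=O)/C(OC)=C\OS(=O)(=O)C(F)(F)F
F8 | step 10 | methyl 3-[1-allyl-3-Ar-4-methoxy-2-methyl-5-oxocyclopentyl]-2-methoxyprop-2-enoate, ring carbon cis to the ester (ring stereocentres as in 19) | O=C1[C@@](CC=C)(/C=C(OC)\C(=O)OC)[C@H](C)[C@@H](c2ccc(O[Si](C(C)C)(C(C)C)C(C)C)c(OC)c2)[C@@H]1OC
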